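The numbers in the tables were computed on assumed constants, noise included.

Links cannot be in simple balance with the end groups here: at 55 °C, about twice the first end groups gives 0.0183 M of links against 0.0159 M, and that level already stands at the first reading.

| flask | first end groups | second end groups | temperature | remark | time |
|---|---|---|---|---|---|
| dusk | 0.10 M | 0.11 M | 55 °C | run made earlier |  |
| noon | 0.14 M | 0.11 M | 66 °C | run made earlier |  |
| midnight | 0.22 M | 0.11 M | 55 °C | run made earlier |  |
| spring | 0.10 M | 0.055 M | 66 °C | run made earlier |  |
| north-east | 0.10 M | 0.110 M (fed, over 1.0 min) | 60 °C | all else is in the flask from the start; the feed brings no volume worth counting | 5.0 min |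
| north-west | 0.10 M | 0.110 M |  | everything together at the start at 20 °C, warmed to 60 °C at 1.0 min | 5.0 min |
| east | 0.10 M | 0.110 M (fed, over 1.0 min) |  | the addition at 20 °C, then warmed to 60 °C; the feed brings no volume worth counting | 5.0 min |
| north | 0.10 M (fed, over 1.0 min) | 0.110 M | 60 °C | all else is in the flask from the start; the feed brings no volume worth counting | 5.0 min |
| south-east | 0.10 M | 0.110 M | 60 °C | everything together at the start | 5.0 min |

| run | time / min | links / % |
|---|---|---|
| dusk | 1.33 | 15.9 |
| dusk | 2.50 | 16.0 |
| dusk | 4.00 | 16.4 |
| dusk | 5.00 | 16.8 |
| noon | 1.00 | 7.9 |
| noon | 2.00 | 9.1 |
| noon | 3.00 | 8.9 |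
| noon | 4.00 | 8.6 |
| midnight | 1.00 | 8.3 |
| midnight | 2.00 | 8.2 |
| midnight | 3.00 | 8.5 |
| midnight | 4.00 | 8.2 |
| spring | 0.333 | 3.1 |
| spring | 0.667 | 3.0 |
| spring | 1.50 | 3.5 |
| spring | 4.00 | 4.2 |

(standard deviation of a reading: 0.5 percentage points)

- the numbers in the tables scatter by 0.5 percentage points (one standard deviation)

- the best flask by amount of links, in percent of the first end groups charged; "all alike" if 1.5 percentage points covers them all (north-east / north-west / east / north / south-east / all alike)
- amount of links at the end, in percent of the first end groups charged, north-east
- amount of links at the end, in percent of the first end groups charged, north-west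
- amount of links at the end, in percent of the first end groups charged, east
- amount of links at the end, in percent of the first end groups charged, north
- amount of links at the end, in percent of the first end groups charged, south-east

Note for the bench: the runs read best as a flask in which most second end groups are consumed by a route that gives no links, while the link share, a selectivity that rises with concentration, equals twice c times [second end groups]. Here c is plateau links divided by the square of the charged second end groups, which reads 1.41 M⁻¹ at 55 °C and 1.02 M⁻¹ at 66 °C, so the geometric mean gives the link constant at 60 °C, 1.20 M⁻¹. South-east should therefore end near 14.5%. If the spring plateau marks the end of its second end groups, they went at 0.165 M min⁻¹ or faster at 66 °C, which is faster than the feed of 0.110 M min⁻¹, so north-east should hold [second end groups] low and end far below south-east. Since c reads larger cold, north-west should lead, with east between it and south-east. No run shows second end groups standing without first end groups, and north is left without a number here. Not to be touched: the cold start with everything charged together.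

The forecast gave 15.4%, 15.5%, 15.4%, 15.4% and 15.6% for north-east, north-west, east, north and south-east, hence all alike, holding that “four minutes erases the history of feeding or warming”.

The flasks gave 0.192%, 22.5%, 17.4%, 5.08% and 13.5% in that order, so the best is north-west.

    links ⇌ isomer of the product (K = 0.420, k = 0.0330 s⁻¹, Ea = 88.0 kJ mol⁻¹, ΔH = 9.00 kJ mol⁻¹)
    second end groups → decomposed reagent (k = 0.0410 s⁻¹, Ea = 76.0 kJ mol⁻¹)
    first end groups + second end groups → links (k = 0.700 M⁻¹ s⁻¹, Ea = 55.0 kJ mol⁻¹)
    first end groups + second end groups → rings, rate k4*[first end groups] as long as [second end groups] is above zero (k = 0.130 s⁻¹, Ea = 94.0 kJ mol⁻¹)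
    (constants at 60 °C)

In north-east at 0.453 min, first end groups had a half-life of 0.32 min by the step to rings, which is shorter than the 1.0 min of the feed. Read through c, the 0.192% of links per ring in north-east corresponds to a mean [second end groups], taken over the first end groups that reacted, of 8.01 × 10⁻⁴ M, hardly any of the charge, and rings stood at 99.7%.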